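**Plan**
- **Retrosynthetic cuts, in order:** (a) 13 benzyl ethers and one diphenylmethylene acetal. (b) O1–C2 and C3–C4 of the upper pyran ring in one retro-[4+2], which also opens the 16-membered ring. (c) C4–C4a, giving the A-ring phenol and the 8-formyl group of the lower flavan. (d) The enol gallate, giving an aryl alkyne and the acid. (e) The ester at the lower O3. (f) The diaryl ether.
- **Enabling feature:** C4 is a methine between two phloroglucinol rings (upper A ring and lower C8) and lies ortho to O1. O1–C8a–C4a–C4 is therefore a latent o-quinone methide. C2–C3, with the B ring on C2 and the galloyloxy group on C3, is a latent (Z)-β-acyloxystyrene.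
- **Forward order of rings:** a helper benzodioxole ring comes first, and both lower flavan rings are bought with epigallocatechin. The chain is joined by the diaryl ether, then the ester, then the enol gallate, then the A ring. In step 12 the C3–C4 bond closes the 16-membered ring and O1–C2 then closes the upper pyran as the last ring.
- **Stereochemistry:** the lower C2/C3 come from (−)-epigallocatechin. The upper 2,3-cis relation comes from suprafacial addition to the Z alkene, and the 3,4-trans relation from an exo approach. The absolute sense comes from the chiral acid together with the chiral tether, and both carbinol epimers converge through the planar methide.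

Key step: step 12

Assumption: 3, 8, 14 and 16 are taken as catalogue compounds, flavan numbering is used ("upper" is the unit bearing the C4–aryl bond, "lower" is the unit bonded through C8), and 18 is carried as both C4 epimers, so its SMILES leaves that centre open.

Step 1
Reactants: 1 methyl gallate
Product: 2 methyl 7-hydroxy-2,2-diphenyl-1,3-benzodioxole-5-carboxylate
Conditions: Ph2CCl2, K2CO3, MeCN, rt
Reagents that add atoms: dichlorodiphenylmethane ClC(Cl)(c1ccccc1)c1ccccc1
Why: Diphenylmethylene acetal formation ties up two vicinal phenols of the pyrogallol, leaves exactly one phenol free, and gives a group that falls in the final hydrogenolysis.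

Step 2
Reactants: 3 3,4,5-tris(benzyloxy)benzaldehyde
Product: 4 2-bromo-3,4,5-tris(benzyloxy)benzaldehyde
Conditions: NBS, MeCN, rt, dark
Reagents that add atoms: N-bromosuccinimide O=C1CCC(=O)N1Br
Why: Electrophilic aromatic bromination can only reach the two equivalent free positions, which lie ortho to the formyl group and para to a benzyloxy group.

Step 3
Reactants: 2 methyl 7-hydroxy-2,2-diphenyl-1,3-benzodioxole-5-carboxylate; 4 2-bromo-3,4,5-tris(benzyloxy)benzaldehyde
Product: 5 methyl 7-[2,3,4-tris(benzyloxy)-6-formylphenoxy]-2,2-diphenyl-1,3-benzodioxole-5-carboxylate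
Conditions: CuI (20 mol %), N,N-dimethylglycine, Cs2CO3, dioxane, 100 °C
Reagents that add atoms: none
Why: This is a ligand-accelerated Ullmann diaryl ether coupling, in which the ortho-formyl group activates the C–Br bond and the phenol carries only one small ortho substituent.

Step 4
Reactants: 5 diaryl ether aldehyde
Product: 6 methyl 7-[2,3,4-tris(benzyloxy)-6-ethynylphenoxy]-2,2-diphenyl-1,3-benzodioxole-5-carboxylate
Conditions: Ohira–Bestmann reagent, K2CO3, MeOH–THF, rt
Reagents that add atoms: dimethyl (1-diazo-2-oxopropyl)phosphonate COP(=O)(OC)C(=[N+]=[N-])C(C)=O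
Why: Ohira–Bestmann (Seyferth–Gilbert) homologation turns the non-enolisable aryl aldehyde into the terminal alkyne under conditions that spare the methyl ester and the acetal.

Step 5
Reactants: 6 alkyne methyl ester
Product: 7 7-[2,3,4-tris(benzyloxy)-6-ethynylphenoxy]-2,2-diphenyl-1,3-benzodioxole-5-carboxylic acid
Conditions: LiOH, THF–MeOH–H2O, 45 °C; then 1 M HCl
Reagents that add atoms: lithium hydroxide [Li+].[OH-]
Why: Saponification cleaves the only ester present, and the ethers, acetal and alkyne are inert to hydroxide.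

Step 6
Reactants: 8 (−)-epigallocatechin
Product: 9 (2R,3R)-5,7,3',4',5'-penta-O-benzylepigallocatechin
Conditions: BnBr (5.5 equiv), K2CO3, DMF, 0 °C to rt, Ar
Reagents that add atoms: benzyl bromide BrCc1ccccc1
Why: Williamson etherification alkylates the five phenols only, because carbonate does not deprotonate the secondary 3-OH, and both stereocentres are carried over from 8.

Step 7
Reactants: 9 penta-O-benzylepigallocatechin
Product: 10 (2R,3R)-8-bromo-penta-O-benzylepigallocatechin
Conditions: NBS (1.0 equiv), CH2Cl2, −78 to 0 °C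
Reagents that add atoms: N-bromosuccinimide O=C1CCC(=O)N1Br
Why: Electrophilic bromination of benzylated flavan-3-ols is known to take place selectively at C8, the most nucleophilic position of the phloroglucinol ring.

Step 8
Reactants: 10 8-bromo-penta-O-benzylepigallocatechin
Product: 12 (2R,3R)-8-formyl-penta-O-benzylepigallocatechin, via dilithio species 11 (not isolated)
Conditions: n-BuLi (2.2 equiv), THF, −78 °C; DMF; AcOH quench
Reagents that add atoms: N,N-dimethylformamide CN(C)C=O
Why: Deprotonation of the alcohol, bromine–lithium exchange and Bouveault formylation place the future C4 carbon regiospecifically at C8 without protecting the alcohol.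

Step 9
Reactants: 7 alkyne acid; 12 8-formyl-penta-O-benzylepigallocatechin
Product: 13 alkyne aldehyde ester (3-O-acyl derivative of 12 with acid 7)
Conditions: DCC, DMAP, CH2Cl2, rt
Reagents that add atoms: none
Why: Steglich esterification is the standard way to acylate the axial 3-OH of benzylated epi-series flavanols with gallic-type acids, and it retains configuration because the C–O bond is not touched.

Step 10
Reactants: 13 alkyne aldehyde ester; 14 3,4,5-tris(benzyloxy)benzoic acid
Product: 15 (Z)-enol gallate aldehyde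
Conditions: [Ru(η3-methallyl)2(dppb)] (2 mol %), toluene, 50 °C
Reagents that add atoms: none
Why: Ruthenium-catalysed anti-Markovnikov hydro-oxycarbonylation of a terminal alkyne proceeds through a vinylidene complex and gives the (Z)-enol ester, so it installs the 3-O-galloyl group and the alkene geometry together.

Step 11
Reactants: 15 (Z)-enol gallate aldehyde; 16 3,5-bis(benzyloxy)phenol
Product: 18 o-hydroxybenzhydrol (both C4 epimers), via magnesium phenolate 17 (not isolated)
Conditions: 16, EtMgBr (1.0 equiv), Et2O, 0 °C; swap to toluene; 15, 0 °C to rt; pH 7 buffer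
Reagents that add atoms: none
Why: Magnesium-phenolate-directed ortho-hydroxyalkylation delivers the aldehyde through a six-membered chelate to the carbon next to the phenolate oxygen only, and the new carbinol centre need not be controlled because step 12 erases it.

Step 12
Reactants: 18 o-hydroxybenzhydrol (both C4 epimers)
Product: 20 fully protected target (13 benzyl ethers plus one diphenylmethylene acetal; upper unit 2R 3R 4R; lower unit 2R 3R), via o-quinone methide 19 (not isolated)
Conditions: 3,3'-bis(2,4,6-triisopropylphenyl)-BINOL N-triflylphosphoramide (10 mol %, enantiomer giving the (2R,3R,4R) upper unit), 5 Å MS, toluene (1 mM), rt to 60 °C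
Reagents that add atoms: none
Why: Proposed new method: the acid dehydrates either C4 epimer of 18 to the same planar, hydrogen-bonded (E)-o-quinone methide 19 (O1=C8a–C4a=C4), whose C4 is attacked by C3 of the tethered (Z)-enol gallate in a strongly asynchronous inverse-demand hetero-Diels–Alder reaction, so that C3–C4 forms first and O1–C2 last. The closest known reaction type is the Brønsted-acid-catalysed [4+2] of o-hydroxybenzhydrols with styrenes and enol derivatives to 2,4-diarylchromans, which is known intermolecularly and for small tethers but not as a macrocyclisation or with a β-acyloxystyrene. The 16-membered ring closes through the C3–C4 bond in the bridged mode (the tether ends on the C4 aryl and on the C2 aryl), and the pyran closes as the six-membered [4π+2π] ring when O1 collapses on the benzylic C2. The C2/C3 cis relation follows from suprafacial addition to the Z alkene, the C3/C4 trans relation from the exo approach to the E methide, in which the B ring and the bulky galloyloxy group point away from the A ring and its 5-benzyloxy group, and the absolute sense from the methide face left open by the chiral phosphoramide anion acting together with the (2R,3R)-flavan tether. The required regioselectivity is secured by the acyl group, which mutes the enol oxygen so that the 4'-benzyloxy/2'-aryloxy B ring stabilises charge at C2 and C3 becomes the nucleophilic carbon. Chemoselectivity over Friedel–Crafts capture is expected because the nucleophilic arene CH positions (lower C6, upper C6 and C8) are each flanked by two oxygens and would give a crowded, reversibly formed triarylmethane, while high dilution suppresses dimerisation and the long-lived, donor-stabilised methide can wait for the slow ring closure.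

Step 13
Reactants: 20 fully protected target
Product: 21 target CNP0601265.1
Conditions: H2 (1 atm), Pd(OH)2/C, THF–MeOH, rt; filtration under Ar
Reagents that add atoms: none
Why: Global hydrogenolysis removes all benzyl ethers and the diphenylmethylene acetal under the conditions used for benzylated proanthocyanidin gallates, which leave the esters, the diaryl ether, the C2–O1 bonds and all five stereocentres intact.

**Compound list**
1 | methyl gallate | COC(=O)c1cc(O)c(O)c(O)c1 | starting material
2 | methyl 7-hydroxy-2,2-diphenyl-1,3-benzodioxole-5-carboxylate | COC(=O)c1cc(O)c2OC(c3ccccc3)(c3ccccc3)Oc2c1 | intermediate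
3 | 3,4,5-tris(benzyloxy)benzaldehyde | O=Cc1cc(OCc2ccccc2)c(OCc2ccccc2)c(OCc2ccccc2)c1 | starting material
4 | 2-bromo-3,4,5-tris(benzyloxy)benzaldehyde | O=Cc1cc(OCc2ccccc2)c(OCc2ccccc2)c(OCc2ccccc2)c1Br | intermediate
5 | methyl 7-[2,3,4-tris(benzyloxy)-6-formylphenoxy]-2,2-diphenyl-1,3-benzodioxole-5-carboxylate | COC(=O)c1cc(Oc2c(C=O)cc(OCc3ccccc3)c(OCc3ccccc3)c2OCc2ccccc2)c2OC(c3ccccc3)(c3ccccc3)Oc2c1 | intermediate
6 | methyl 7-[2,3,4-tris(benzyloxy)-6-ethynylphenoxy]-2,2-diphenyl-1,3-benzodioxole-5-carboxylate | COC(=O)c1cc(Oc2c(C#C)cc(OCc3ccccc3)c(OCc3ccccc3)c2OCc2ccccc2)c2OC(c3ccccc3)(c3ccccc3)Oc2c1 | intermediate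
7 | 7-[2,3,4-tris(benzyloxy)-6-ethynylphenoxy]-2,2-diphenyl-1,3-benzodioxole-5-carboxylic acid | OC(=O)c1cc(Oc2c(C#C)cc(OCc3ccccc3)c(OCc3ccccc3)c2OCc2ccccc2)c2OC(c3ccccc3)(c3ccccc3)Oc2c1 | intermediate
8 | (−)-epigallocatechin (2R,3R) | O[C@@H]1Cc2c(O)cc(O)cc2O[C@@H]1c1cc(O)c(O)c(O)c1 | starting material
9 | (2R,3R)-5,7,3',4',5'-penta-O-benzylepigallocatechin | O[C@@H]1Cc2c(OCc3ccccc3)cc(OCc3ccccc3)cc2O[C@@H]1c1cc(OCc2ccccc2)c(OCc2ccccc2)c(OCc2ccccc2)c1 | intermediate
10 | (2R,3R)-8-bromo-penta-O-benzylepigallocatechin | O[C@@H]1Cc2c(OCc3ccccc3)cc(OCc3ccccc3)c(Br)c2O[C@@H]1c1cc(OCc2ccccc2)c(OCc2ccccc2)c(OCc2ccccc2)c1 | intermediate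
11 | 8-lithio lithium 3-alkoxide of 9 (dilithio species) | [Li]O[C@@H]1Cc2c(OCc3ccccc3)cc(OCc3ccccc3)c([Li])c2O[C@@H]1c1cc(OCc2ccccc2)c(OCc2ccccc2)c(OCc2ccccc2)c1 | intermediate
12 | (2R,3R)-8-formyl-penta-O-benzylepigallocatechin | O[C@@H]1Cc2c(OCc3ccccc3)cc(OCc3ccccc3)c(C=O)c2O[C@@H]1c1cc(OCc2ccccc2)c(OCc2ccccc2)c(OCc2ccccc2)c1 | intermediate
13 | alkyne aldehyde ester (12 acylated at O3 by 7) | O=C(O[C@@H]1Cc2c(OCc3ccccc3)cc(OCc3ccccc3)c(C=O)c2O[C@@H]1c1cc(OCc2ccccc2)c(OCc2ccccc2)c(OCc2ccccc2)c1)c1cc(Oc2c(C#C)cc(OCc3ccccc3)c(OCc3ccccc3)c2OCc2ccccc2)c2OC(c3ccccc3)(c3ccccc3)Oc2c1 | intermediate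
14 | 3,4,5-tris(benzyloxy)benzoic acid | OC(=O)c1cc(OCc2ccccc2)c(OCc2ccccc2)c(OCc2ccccc2)c1 | starting material
15 | (Z)-enol gallate aldehyde | O=C(O[C@@H]1Cc2c(OCc3ccccc3)cc(OCc3ccccc3)c(C=O)c2O[C@@H]1c1cc(OCc2ccccc2)c(OCc2ccccc2)c(OCc2ccccc2)c1)c1cc(Oc2c(/C=C\OC(=O)c3cc(OCc4ccccc4)c(OCc4ccccc4)c(OCc4ccccc4)c3)cc(OCc3ccccc3)c(OCc3ccccc3)c2OCc2ccccc2)c2OC(c3ccccc3)(c3ccccc3)Oc2c1 | intermediate
16 | 3,5-bis(benzyloxy)phenol | Oc1cc(OCc2ccccc2)cc(OCc2ccccc2)c1 | starting material
17 | bromomagnesium 3,5-bis(benzyloxy)phenolate | Br[Mg]Oc1cc(OCc2ccccc2)cc(OCc2ccccc2)c1 | intermediate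
18 | o-hydroxybenzhydrol, both C4 epimers | O=C(O[C@@H]1Cc2c(OCc3ccccc3)cc(OCc3ccccc3)c(C(O)c3c(O)cc(OCc4ccccc4)cc3OCc3ccccc3)c2O[C@@H]1c1cc(OCc2ccccc2)c(OCc2ccccc2)c(OCc2ccccc2)c1)c1cc(Oc2c(/C=C\OC(=O)c3cc(OCc4ccccc4)c(OCc4ccccc4)c(OCc4ccccc4)c3)cc(OCc3ccccc3)c(OCc3ccccc3)c2OCc2ccccc2)c2OC(c3ccccc3)(c3ccccc3)Oc2c1 | intermediate
19 | (E)-o-quinone methide | O=C(O[C@@H]1Cc2c(OCc3ccccc3)cc(OCc3ccccc3)c(/C=C3/C(=O)C=C(OCc4ccccc4)C=C3OCc3ccccc3)c2O[C@@H]1c1cc(OCc2ccccc2)c(OCc2ccccc2)c(OCc2ccccc2)c1)c1cc(Oc2c(/C=C\OC(=O)c3cc(OCc4ccccc4)c(OCc4ccccc4)c(OCc4ccccc4)c3)cc(OCc3ccccc3)c(OCc3ccccc3)c2OCc2ccccc2)c2OC(c3ccccc3)(c3ccccc3)Oc2c1 | intermediate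
20 | fully protected target (upper 2R,3R,4R; lower 2R,3R) | O=C(O[C@@H]1[C@@H]2c3c(OCc4ccccc4)cc(OCc4ccccc4)cc3O[C@@H]1c1cc(OCc4ccccc4)c(OCc4ccccc4)c(OCc4ccccc4)c1Oc1cc(cc3OC(c4ccccc4)(c4ccccc4)Oc13)C(=O)O[C@@H]1Cc3c(OCc4ccccc4)cc(OCc4ccccc4)c2c3O[C@@H]1c1cc(OCc4ccccc4)c(OCc4ccccc4)c(OCc4ccccc4)c1)c1cc(OCc4ccccc4)c(OCc4ccccc4)c(OCc4ccccc4)c1 | intermediate
21 | CNP0601265.1 | O=C(O[C@@H]1[C@@H]2c3c(O)cc(O)cc3O[C@@H]1c1cc(O)c(O)c(O)c1Oc1cc(cc(O)c1O)C(=O)O[C@@H]1Cc3c(O)cc(O)c2c3O[C@@H]1c1cc(O)c(O)c(O)c1)c1cc(O)c(O)c(O)c1 | target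

**Total steps:** 13.
**Longest linear sequence:** 9 (steps 1, 3, 4, 5, 9, 10, 11, 12, 13).

**Steps most likely to fail**

1. **Step 12.**
   - *What may go wrong:* the doubly donor-stabilised methide may be too weak an electrophile for the acyloxy-deactivated alkene at macrocyclisation dilution. Ring closure could then lag behind decomposition, and π-facial or exo/endo selectivity may be poor.
   - *Fallback:* known chemistry, setting out from 6, 12, 14 and 16 and coming back at 20. Alkyne ester 6 and acid 14 are joined under the conditions of step 10 to the methyl ester (Z)-enol gallate F1. Aldehyde 12 and phenolate 17 give, as in step 11, the o-hydroxybenzhydrol with free 3-OH F2. F2 and an excess of F1 are combined at high concentration under Brønsted acid catalysis, in the known intermolecular o-quinone methide/styrene [4+2] mode, to the open bis-flavan methyl ester F3, whose diastereomers can be separated at this stage. Me3SnOH cleaves the methyl ester in preference to the hindered secondary gallate to give the seco acid F4. Shiina macrolactonisation (MNBA, DMAP, high dilution) then closes the 16-membered ring to 20.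

2. **Step 11.**
   - *What may go wrong:* the magnesium alkoxide may lose its oxygen prematurely, so that the methide is captured by a second phenolate. Acyl transfer from the enol gallate to the phenolate is also possible.
   - *Fallback:* sets out from 15 and 16 and comes back at 19. A boron-templated condensation (PhB(OH)2, catalytic propionic acid, toluene, azeotropic water removal) joins the aldehyde and the phenol ortho-specifically to the 2-phenyl-4H-1,3,2-benzodioxaborin F5. This is a neutral, storable masked methide. Under the conditions of step 12 it releases 19 directly, so the free benzhydrol is bypassed.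

3. **Step 3.**
   - *What may go wrong:* copper insertion and ligand exchange may be slow at a bromide flanked by two ortho substituents, with competing hydrodebromination and aldehyde degradation at 100 °C.
   - *Fallback:* sets out from 4 and 2 and comes back at 5. Palladium-catalysed borylation of 4 with tetrahydroxydiboron (XPhos-Pd, KOAc, EtOH) gives 2,3,4-tris(benzyloxy)-6-formylphenylboronic acid F6. F6 is coupled with phenol 2 at room temperature by oxidative Chan–Evans–Lam etherification (Cu(OAc)2, pyridine, 4 Å MS, air, CH2Cl2).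

**Further compounds**
F1 | step 12 | methyl ester (Z)-enol gallate | COC(=O)c1cc(Oc2c(/C=C\OC(=O)c3cc(OCc4ccccc4)c(OCc4ccccc4)c(OCc4ccccc4)c3)cc(OCc3ccccc3)c(OCc3ccccc3)c2OCc2ccccc2)c2OC(c3ccccc3)(c3ccccc3)Oc2c1
F2 | step 12 | o-hydroxybenzhydrol with free 3-OH (both carbinol epimers) | O[C@@H]1Cc2c(OCc3ccccc3)cc(OCc3ccccc3)c(C(O)c3c(O)cc(OCc4ccccc4)cc3OCc3ccccc3)c2O[C@@H]1c1cc(OCc2ccccc2)c(OCc2ccccc2)c(OCc2ccccc2)c1
F3 | step 12 | open bis-flavan methyl ester | O=C(O[C@@H]1[C@@H](c2c(OCc4ccccc4)cc(OCc4ccccc4)c3c2O[C@H](c2cc(OCc4ccccc4)c(OCc4ccccc4)c(OCc4ccccc4)c2)[C@H](O)C3)c3c(OCc4ccccc4)cc(OCc4ccccc4)cc3O[C@@H]1c1cc(OCc4ccccc4)c(OCc4ccccc4)c(OCc4ccccc4)c1Oc1cc(cc3OC(c4ccccc4)(c4ccccc4)Oc13)C(=O)OC)c1cc(OCc4ccccc4)c(OCc4ccccc4)c(OCc4ccccc4)c1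
F4 | step 12 | seco acid | O=C(O[C@@H]1[C@@H](c2c(OCc4ccccc4)cc(OCc4ccccc4)c3c2O[C@H](c2cc(OCc4ccccc4)c(OCc4ccccc4)c(OCc4ccccc4)c2)[C@H](O)C3)c3c(OCc4ccccc4)cc(OCc4ccccc4)cc3O[C@@H]1c1cc(OCc4ccccc4)c(OCc4ccccc4)c(OCc4ccccc4)c1Oc1cc(cc3OC(c4ccccc4)(c4ccccc4)Oc13)C(=O)O)c1cc(OCc4ccccc4)c(OCc4ccccc4)c(OCc4ccccc4)c1
F5 | step 11 | 2-phenyl-4H-1,3,2-benzodioxaborin (both C4 epimers) | O=C(O[C@@H]1Cc2c(OCc3ccccc3)cc(OCc3ccccc3)c(C3OB(c4ccccc4)Oc4cc(OCc5ccccc5)cc(OCc5ccccc5)c34)c2O[C@@H]1c1cc(OCc2ccccc2)c(OCc2ccccc2)c(OCc2ccccc2)c1)c1cc(Oc2c(/C=C\OC(=O)c3cc(OCc4ccccc4)c(OCc4ccccc4)c(OCc4ccccc4)c3)cc(OCc3ccccc3)c(OCc3ccccc3)c2OCc2ccccc2)c2OC(c3ccccc3)(c3ccccc3)Oc2c1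
F6 | step 3 | 2,3,4-tris(benzyloxy)-6-formylphenylboronic acid | O=Cc1cc(OCc2ccccc2)c(OCc2ccccc2)c(OCc2ccccc2)c1B(O)O
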